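The data stem from a simulated flask for an exercise.

The midnight run made 0.809 side product per target by its first reading, and the dawn run, with half the reagent, made 0.339, so I took that ratio to follow the reagent standing in the flask.

| flask | substrate | reagent | remark | time |
|---|---|---|---|---|
| midnight | 1.4 M | 1.82 M | run made earlier |  |
| dawn | 1.4 M | 0.91 M | run made earlier |  |
| north-west | 1.4 M | 1.82 M | a closed flask charged with all of it at once and left for 30 min | 30 min |
| south-east | 1.4 M | 1.82 M | one stirred flow tank at steady state, fed with the mixture as stated, mean residence time 90.0 min |  |
| north | 1.4 M (fed, over 24.0 min) | 1.82 M | all but substrate at the start; substrate goes in evenly over 24.0 min, the run ends at 30 min | 30 min |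
| south-west | 1.4 M | 1.82 M | a single well-mixed tank run continuously and read at steady state, 30 min in it on average |  |

| run | time / min | target / % | side product / % |
|---|---|---|---|
| midnight | 2.50 | 9.4 | 7.6 |
| midnight | 5.00 | 15.2 | 11.4 |
| midnight | 8.00 | 20.4 | 14.1 |
| midnight | 15.0 | 28.2 | 16.1 |
| midnight | 30.0 | 36.8 | 19.1 |
| dawn | 3.00 | 6.2 | 2.1 |
| dawn | 10.0 | 15.3 | 5.2 |
| dawn | 15.0 | 18.8 | 5.4 |
| dawn | 25.0 | 24.1 | 7.5 |
| dawn | 40.0 | 29.2 | 8.3 |

(scatter of a reading: 0.5 percentage points)

- order of the set-ups by the share of target in all that became target or side product, at the outlet or at the end, highest first (north-west / south-east / north / south-west)
- share of target in all that became target or side product, at the outlet or at the end, north-west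
- share of target in all that became target or side product, at the outlet or at the end, south-east
- share of target in all that became target or side product, at the outlet or at the end, north
- share of target in all that became target or side product, at the outlet or at the end, south-west

- the stated concentrations are those of everything mixed, before any reaction; amounts are the same in each set-up
- the feed brings no volume worth counting
- the earlier runs were made in a closed, stirred flask

Dividing the midnight ratio by the reagent charge gave the selectivity factor, side product made per target per molar of standing reagent: 0.444 M⁻¹. Dawn gave 0.372 M⁻¹, from a small reading with a scatter of 0.5 percentage points. The share asked is then one over one plus factor times level.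

Nobody read the reagent, but I let it follow the target rate per substrate left. In the midnight run that rate fell from 0.0411 min⁻¹ to 0.0115 min⁻¹, which put the level near 0.509 M between the last readings. I assumed for this charge that the inverse level climbs steadily, at 0.0629 M⁻¹ min⁻¹, so one turnover lasts 8.73 min, and on that assumption it takes the level to half the charge.

Two extremes bound the closed flask. With reagent held at its charge the share is 55.3%. With the end level after 3.44 turnovers held throughout, it is 84.6%. North-west travels from the first towards the second, and repeats midnight, so I read 65.8%. A tank stands at its outlet level, where reagent fed minus reagent leaving equals reagent used. That gave 0.752 M and 75.0% for south-west, 0.485 M and 82.3% for south-east. In north I expected reagent to stand higher at first, with target forming late, and placed it between north-west and south-west.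

The forecast, against that order, gave south-east > north > south-west > north-west, with 66%, 80%, 76% and 72% for north-west, south-east, north and south-west, holding that “the side reaction has a higher order”.

The flasks gave south-east > south-west > north > north-west: north-west 66.6%, south-east 81.9%, north 70.5%, south-west 74.0%.

    substrate + reagent → target (k = 0.0271 M⁻¹ min⁻¹)
    substrate + 2 reagent → side product (k = 0.0143 M⁻² min⁻¹)
    2 reagent → self-condensation product (k = 0.0154 M⁻¹ min⁻¹)

North-west ended with 16.2% of its reagent, so I took its level midway between charge and end, 1.06 M, and the factor gives 68.0% against the 66.6% it gave. A neighbour of north-west charged with 0.73 M of reagent ended with 20.9% of it, so its midway level was 0.441 M, and the share comes to 83.6%. That flask gave 82.1%, with 4.96% of the substrate charged as side product.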